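**Plan** (locants are the azulene positions of the target: C1–C3, C3a, C4–C8, C8a)
1. Retrosynthesis: remove the two esters (O–C8 angeloyl, O–C4 veratroyl), open the seven-membered ring at C6=C7 (metathesis), cut C4–C5 (2-methylallyl addition to a C4 aldehyde), then cut the five-membered ring at C8a–C1 and C3a–C3.
2. Enabling feature: in ring C1–C2–C3–C3a–C8a the tertiary carbinol C3 and the quaternary C8a are both β to C4. With C4 as an acyl carbon, C3–C3a is an aldol bond and C8a–C1 a homoenolate Michael bond, so the ring is the [3+2] adduct of an enal (C4, C3a, C8a) and isopropyl vinyl ketone (C1, C2, C3).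
3. Forward: acyclic (E)-enal 6 and ketone 7 give the cyclopentane as a cis-fused β-lactone (a temporary C3–O–C4 ring, opened by hydride); then the C4 side chain, the veratrate, metathesis to the seven-membered ring and the angelate last.
4. Stereochemistry: C8 from a Sharpless kinetic resolution; C8a, C3a and C3 in the key step, directed by C8 and locked by the β-lactone; C4 by chelation-controlled Grignard addition.
5. The trans ring fusion follows from the C4 and C8 arms lying trans on the cyclopentane before ring closure. The facial selectivities are predicted from models, not measured.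

Key step: step 6

Step 1
Reactants: 1 ethyl (2E)-3-methyl-4-oxobut-2-enoate
Product: 2 ethyl (2E)-4-hydroxy-3-methylhexa-2,5-dienoate (racemic)
Conditions: CH2=CHMgBr (1.05 equiv), THF, −78 °C; aq. NH4Cl
Reagents that add atoms: vinylmagnesium bromide, C=C[Mg]Br
Why: Grignard 1,2-addition, in which the vinyl reagent attacks the aldehyde at −78 °C much faster than the ester or the alkene, and the new carbinol centre is formed racemic on purpose for resolution in step 2.

Step 2
Reactants: 2 ethyl (2E)-4-hydroxy-3-methylhexa-2,5-dienoate (racemic)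
Product: 3 ethyl (2E,4R)-4-hydroxy-3-methylhexa-2,5-dienoate
Conditions: Ti(OiPr)4 (10 mol %), D-(−)-diisopropyl tartrate (12 mol %), tBuOOH (0.6 equiv), 4 Å molecular sieves, CH2Cl2, −20 °C
Reagents that add atoms: none
Why: Sharpless kinetic resolution of a secondary allylic alcohol, in which the D-(−)-tartrate catalyst epoxidises the vinyl group of the (4S)-alcohol fast and leaves the (4R)-alcohol, whose alkenyl substituent blocks the face of oxygen delivery; the ester-conjugated alkene is too electron-poor to react.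

Step 3
Reactants: 3 ethyl (2E,4R)-4-hydroxy-3-methylhexa-2,5-dienoate
Product: 4 ethyl (2E,4R)-4-{[tert-butyl(dimethyl)silyl]oxy}-3-methylhexa-2,5-dienoate
Conditions: tBuMe2SiCl, imidazole, DMF, rt
Reagents that add atoms: tert-butyl(chloro)dimethylsilane, CC(C)(C)[Si](C)(C)Cl
Why: Imidazole-promoted silylation masks the bis-allylic alcohol so that it is not oxidised in step 5 and cannot trap the acyl azolium in step 6, and the stereocentre is not touched.

Step 4
Reactants: 4 ethyl (2E,4R)-4-{[tert-butyl(dimethyl)silyl]oxy}-3-methylhexa-2,5-dienoate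
Product: 5 (2E,4R)-4-{[tert-butyl(dimethyl)silyl]oxy}-3-methylhexa-2,5-dien-1-ol
Conditions: iBu2AlH (2.2 equiv), CH2Cl2, −78 °C; aq. potassium sodium tartrate
Reagents that add atoms: none
Why: Ester reduction by 1,2-hydride addition of iBu2AlH gives the allylic alcohol without touching the alkenes or the silyl ether.

Step 5
Reactants: 5 (2E,4R)-4-{[tert-butyl(dimethyl)silyl]oxy}-3-methylhexa-2,5-dien-1-ol
Product: 6 (2E,4R)-4-{[tert-butyl(dimethyl)silyl]oxy}-3-methylhexa-2,5-dienal
Conditions: activated MnO2 (excess), CH2Cl2, rt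
Reagents that add atoms: none
Why: Allylic oxidation with MnO2 converts the primary allylic alcohol to the enal with retention of the (E) geometry.

Step 6
Reactants: 6 (2E,4R)-4-{[tert-butyl(dimethyl)silyl]oxy}-3-methylhexa-2,5-dienal; 7 4-methylpent-1-en-3-one
Product: 9 (1R,2S,5R)-2-[(1R)-1-{[tert-butyl(dimethyl)silyl]oxy}prop-2-en-1-yl]-2-methyl-5-(propan-2-yl)-6-oxabicyclo[3.2.0]heptan-7-one, via azolium enolate 8 (not isolated)
Conditions: 1,3-bis(2,4,6-trimethylphenyl)imidazolium chloride (10 mol %), DBU (15 mol %), THF, 0 °C to rt, 7 (1.5 equiv) added slowly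
Reagents that add atoms: none
Why: Proposed new method: the carbene adds to the aldehyde of 6 to give a Breslow intermediate whose homoenolate carbon (the fully substituted β-carbon, future C8a) attacks the unhindered CH2 terminus of 7 (C8a–C1 bond); the azolium enolate 8 then closes on the isopropyl ketone by a 5-(enolexo)-exo-trig aldol (C3a–C3 bond), and the tertiary alkoxide acylates the acyl azolium by a 4-exo-trig lactonisation that releases the carbene. The closest known reaction type is the imidazolylidene-catalysed homoenolate annulation of enals with chalcones (Michael addition, aldol, β-lactone), and β,β-disubstituted enals are known to form quaternary carbons as homoenolates with other electrophiles; the pairing of such an enal with an alkyl vinyl ketone and isolation of the β-lactone is the new part. C8a is set by the C8 stereocentre of 6, the electrophile approaching the homoenolate face anti to the vinyl group with the silyloxy group inside and H outside next to the methyl group (inside-alkoxy model). C3a and C3 follow from the aldol, in which the methyl group on C8a and not the branched C8 arm eclipses the enolate (1,3-allylic strain) so that the acyl carbon ends cis to the methyl group, and from the β-lactone, which can close only when the C3 oxygen and the C3a acyl group are cis; the aldol is reversible and lactonisation drains the cis aldolate. The step needs homoenolate instead of acyl-anion (Stetter-type) reactivity and conjugate instead of carbonyl addition, which the N-mesityl imidazolylidene and the unsubstituted vinyl terminus of 7 should secure, and slow addition of 7 limits its oligomerisation by the carbene.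

Step 7
Reactants: 9 (1R,2S,5R)-2-[(1R)-1-{[tert-butyl(dimethyl)silyl]oxy}prop-2-en-1-yl]-2-methyl-5-(propan-2-yl)-6-oxabicyclo[3.2.0]heptan-7-one
Product: 10 (1R,2S,3S)-3-[(1R)-1-{[tert-butyl(dimethyl)silyl]oxy}prop-2-en-1-yl]-2-(hydroxymethyl)-3-methyl-1-(propan-2-yl)cyclopentan-1-ol
Conditions: LiAlH4, THF, 0 °C
Reagents that add atoms: none
Why: LiAlH4 lactone reduction opens the strained β-lactone at the acyl carbon to the primary alcohol and frees the tertiary alcohol with its C–O bond, and so the configuration at C3, intact.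

Step 8
Reactants: 10 (1R,2S,3S)-3-[(1R)-1-{[tert-butyl(dimethyl)silyl]oxy}prop-2-en-1-yl]-2-(hydroxymethyl)-3-methyl-1-(propan-2-yl)cyclopentan-1-ol
Product: 11 (1R,2S,5R)-2-[(1R)-1-{[tert-butyl(dimethyl)silyl]oxy}prop-2-en-1-yl]-5-hydroxy-2-methyl-5-(propan-2-yl)cyclopentane-1-carbaldehyde
Conditions: Dess–Martin periodinane, pyridine, CH2Cl2, 0 °C; used crude
Reagents that add atoms: none
Why: Dess–Martin oxidation converts only the primary alcohol, since the tertiary one cannot be oxidised, and the buffered non-basic medium should keep the β-hydroxy aldehyde from retro-aldol cleavage and from epimerisation at C3a.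

Step 9
Reactants: 11 (1R,2S,5R)-2-[(1R)-1-{[tert-butyl(dimethyl)silyl]oxy}prop-2-en-1-yl]-5-hydroxy-2-methyl-5-(propan-2-yl)cyclopentane-1-carbaldehyde
Product: 12 (1R,2S,3S)-3-[(1R)-1-{[tert-butyl(dimethyl)silyl]oxy}prop-2-en-1-yl]-2-[(1S)-1-hydroxy-3-methylbut-3-en-1-yl]-3-methyl-1-(propan-2-yl)cyclopentan-1-ol
Conditions: CH2=C(CH3)CH2MgCl (3 equiv), THF, −78 °C; aq. NH4Cl
Reagents that add atoms: 2-methylallylmagnesium chloride, CC(=C)C[Mg]Cl
Why: Chelation-controlled Grignard addition, in which the first equivalent forms the magnesium alkoxide at the C3 oxygen, this binds the aldehyde oxygen in a six-membered chelate cis-fused to the cyclopentane, and the 2-methylallyl group adds to the chelate face turned away from the C8a methyl group, which sets C4 as (S).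

Step 10
Reactants: 12 (1R,2S,3S)-3-[(1R)-1-{[tert-butyl(dimethyl)silyl]oxy}prop-2-en-1-yl]-2-[(1S)-1-hydroxy-3-methylbut-3-en-1-yl]-3-methyl-1-(propan-2-yl)cyclopentan-1-ol
Product: 13 (1S)-1-[(1S,2R,5S)-5-[(1R)-1-{[tert-butyl(dimethyl)silyl]oxy}prop-2-en-1-yl]-2-hydroxy-5-methyl-2-(propan-2-yl)cyclopentyl]-3-methylbut-3-en-1-yl 3,4-dimethoxybenzoate
Conditions: 3,4-dimethoxybenzoyl chloride, Et3N, DMAP (cat.), CH2Cl2, 0 °C to rt
Reagents that add atoms: 3,4-dimethoxybenzoyl chloride, COc1ccc(cc1OC)C(=O)Cl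
Why: DMAP-catalysed acyl chloride esterification acylates the secondary C4 hydroxyl, while the tertiary C3 hydroxyl next to the isopropyl group is too hindered to react.

Step 11
Reactants: 13 (1S)-1-[(1S,2R,5S)-5-[(1R)-1-{[tert-butyl(dimethyl)silyl]oxy}prop-2-en-1-yl]-2-hydroxy-5-methyl-2-(propan-2-yl)cyclopentyl]-3-methylbut-3-en-1-yl 3,4-dimethoxybenzoate
Product: 14 (1S)-1-[(1S,2R,5S)-2-hydroxy-5-[(1R)-1-hydroxyprop-2-en-1-yl]-5-methyl-2-(propan-2-yl)cyclopentyl]-3-methylbut-3-en-1-yl 3,4-dimethoxybenzoate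
Conditions: HF·pyridine, pyridine, THF, 0 °C to rt
Reagents that add atoms: none
Why: Fluoride-mediated desilylation with buffered HF·pyridine cleaves the Si–O bond without acyl migration or ester cleavage and frees the allylic C8 alcohol.

Step 12
Reactants: 14 (1S)-1-[(1S,2R,5S)-2-hydroxy-5-[(1R)-1-hydroxyprop-2-en-1-yl]-5-methyl-2-(propan-2-yl)cyclopentyl]-3-methylbut-3-en-1-yl 3,4-dimethoxybenzoate
Product: 15 (3R,3aS,4S,8R,8aS)-3,8-dihydroxy-6,8a-dimethyl-3-(propan-2-yl)-1,2,3,3a,4,5,8,8a-octahydroazulen-4-yl 3,4-dimethoxybenzoate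
Conditions: second-generation Hoveyda–Grubbs catalyst (10 mol %), toluene (2 mM), 80 °C
Reagents that add atoms: none
Why: Ring-closing metathesis, in which the ruthenium alkylidene forms at the monosubstituted vinyl group and closes on the 1,1-disubstituted alkene to give the trisubstituted C6=C7 bond with loss of ethene, and the ring forms trans-fused because the two arms are trans on the cyclopentane.

Step 13
Reactants: 15 (3R,3aS,4S,8R,8aS)-3,8-dihydroxy-6,8a-dimethyl-3-(propan-2-yl)-1,2,3,3a,4,5,8,8a-octahydroazulen-4-yl 3,4-dimethoxybenzoate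
Product: 16 (3R,3aS,4S,8R,8aS)-3-hydroxy-6,8a-dimethyl-8-{[(2Z)-2-methylbut-2-enoyl]oxy}-3-(propan-2-yl)-1,2,3,3a,4,5,8,8a-octahydroazulen-4-yl 3,4-dimethoxybenzoate
Conditions: angelic acid, 2,4,6-trichlorobenzoyl chloride, Et3N, toluene, rt; then 15, 80 °C
Reagents that add atoms: angelic acid, C/C=C(/C)C(=O)O
Why: Yamaguchi-type esterification through the mixed anhydride of angelic acid, run without a nucleophilic catalyst so that the (Z)-alkene should not isomerise to the tiglate, acylates the secondary allylic C8 alcohol and leaves the tertiary C3 alcohol free.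

**Compound list**
1 | ethyl (2E)-3-methyl-4-oxobut-2-enoate | CCOC(=O)/C=C(C)/C=O | starting material
2 | ethyl (2E)-4-hydroxy-3-methylhexa-2,5-dienoate (racemic) | CCOC(=O)/C=C(C)/C(O)C=C | intermediate
3 | ethyl (2E,4R)-4-hydroxy-3-methylhexa-2,5-dienoate | C=C[C@@H](O)/C(C)=C/C(=O)OCC | intermediate
4 | ethyl (2E,4R)-4-{[tert-butyl(dimethyl)silyl]oxy}-3-methylhexa-2,5-dienoate | C=C[C@@H](O[Si](C)(C)C(C)(C)C)/C(C)=C/C(=O)OCC | intermediate
5 | (2E,4R)-4-{[tert-butyl(dimethyl)silyl]oxy}-3-methylhexa-2,5-dien-1-ol | C=C[C@@H](O[Si](C)(C)C(C)(C)C)/C(C)=C/CO | intermediate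
6 | (2E,4R)-4-{[tert-butyl(dimethyl)silyl]oxy}-3-methylhexa-2,5-dienal | C=C[C@@H](O[Si](C)(C)C(C)(C)C)/C(C)=C/C=O | intermediate
7 | 4-methylpent-1-en-3-one (isopropyl vinyl ketone) | C=CC(=O)C(C)C | starting material
8 | azolium enolate: (3S,4R)-1-[1,3-bis(2,4,6-trimethylphenyl)imidazol-3-ium-2-yl]-4-{[tert-butyl(dimethyl)silyl]oxy}-3-methyl-3-(4-methyl-3-oxopentyl)hexa-1,5-dien-1-olate | C=C[C@@H](O[Si](C)(C)C(C)(C)C)[C@@](C)(CCC(=O)C(C)C)C=C([O-])c1n(-c2c(C)cc(C)cc2C)cc[n+]1-c1c(C)cc(C)cc1C | intermediate (not isolated)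
9 | (1R,2S,5R)-2-[(1R)-1-{[tert-butyl(dimethyl)silyl]oxy}prop-2-en-1-yl]-2-methyl-5-(propan-2-yl)-6-oxabicyclo[3.2.0]heptan-7-one | C=C[C@@H](O[Si](C)(C)C(C)(C)C)[C@@]1(C)CC[C@]2(C(C)C)OC(=O)[C@H]12 | intermediate
10 | (1R,2S,3S)-3-[(1R)-1-{[tert-butyl(dimethyl)silyl]oxy}prop-2-en-1-yl]-2-(hydroxymethyl)-3-methyl-1-(propan-2-yl)cyclopentan-1-ol | C=C[C@@H](O[Si](C)(C)C(C)(C)C)[C@@]1(C)CC[C@@](O)(C(C)C)[C@@H]1CO | intermediate
11 | (1R,2S,5R)-2-[(1R)-1-{[tert-butyl(dimethyl)silyl]oxy}prop-2-en-1-yl]-5-hydroxy-2-methyl-5-(propan-2-yl)cyclopentane-1-carbaldehyde | C=C[C@@H](O[Si](C)(C)C(C)(C)C)[C@@]1(C)CC[C@@](O)(C(C)C)[C@@H]1C=O | intermediate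
12 | (1R,2S,3S)-3-[(1R)-1-{[tert-butyl(dimethyl)silyl]oxy}prop-2-en-1-yl]-2-[(1S)-1-hydroxy-3-methylbut-3-en-1-yl]-3-methyl-1-(propan-2-yl)cyclopentan-1-ol | C=C[C@@H](O[Si](C)(C)C(C)(C)C)[C@@]1(C)CC[C@@](O)(C(C)C)[C@@H]1[C@@H](O)CC(C)=C | intermediate
13 | (1S)-1-[(1S,2R,5S)-5-[(1R)-1-{[tert-butyl(dimethyl)silyl]oxy}prop-2-en-1-yl]-2-hydroxy-5-methyl-2-(propan-2-yl)cyclopentyl]-3-methylbut-3-en-1-yl 3,4-dimethoxybenzoate | C=C[C@@H](O[Si](C)(C)C(C)(C)C)[C@@]1(C)CC[C@@](O)(C(C)C)[C@@H]1[C@@H](OC(=O)c2ccc(OC)c(OC)c2)CC(C)=C | intermediate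
14 | (1S)-1-[(1S,2R,5S)-2-hydroxy-5-[(1R)-1-hydroxyprop-2-en-1-yl]-5-methyl-2-(propan-2-yl)cyclopentyl]-3-methylbut-3-en-1-yl 3,4-dimethoxybenzoate | C=C[C@@H](O)[C@@]1(C)CC[C@@](O)(C(C)C)[C@@H]1[C@@H](OC(=O)c2ccc(OC)c(OC)c2)CC(C)=C | intermediate
15 | (3R,3aS,4S,8R,8aS)-3,8-dihydroxy-6,8a-dimethyl-3-(propan-2-yl)-1,2,3,3a,4,5,8,8a-octahydroazulen-4-yl 3,4-dimethoxybenzoate | O[C@@H]1C=C(C)C[C@H](OC(=O)c2ccc(OC)c(OC)c2)[C@@H]2[C@]1(C)CC[C@@]2(O)C(C)C | intermediate
16 | (3R,3aS,4S,8R,8aS)-3-hydroxy-6,8a-dimethyl-8-{[(2Z)-2-methylbut-2-enoyl]oxy}-3-(propan-2-yl)-1,2,3,3a,4,5,8,8a-octahydroazulen-4-yl 3,4-dimethoxybenzoate | C/C=C(/C)C(=O)O[C@@H]1C=C(C)C[C@H](OC(=O)c2ccc(OC)c(OC)c2)[C@@H]2[C@]1(C)CC[C@@]2(O)C(C)C | target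

**Total step count:** 13. **Longest linear sequence:** 13 steps (1 to 16); 7 enters at step 6.

**Steps most likely to fail**

Step 6 (Proposed new method). What may go wrong: acyl-anion (Stetter-type) addition or carbene-induced oligomerisation of the vinyl ketone outrunning homoenolate attack at the hindered carbon; expulsion of the γ-silyloxy group from the homoenolate; poor facial selectivity at C8a. Fallback, from 6 and 7, returning at 11 (9 and 10 are passed by): 7 is treated with HBr and then ethane-1,2-diol to give 2-(2-bromoethyl)-2-(propan-2-yl)-1,3-dioxolane F1. Its Grignard reagent, with CuBr·SMe2 and Me3SiCl, adds 1,4 to enal 6 (organocopper conjugate addition, a known route to quaternary carbons on β,β-disubstituted enals, expected anti to the silyloxy group with H inside). Work-up gives (3S,4R)-4-{[tert-butyl(dimethyl)silyl]oxy}-3-methyl-3-{2-[2-(propan-2-yl)-1,3-dioxolan-2-yl]ethyl}hex-5-enal F2. Pyridinium tosylate in wet acetone removes the dioxolane to give (3S,4R)-4-{[tert-butyl(dimethyl)silyl]oxy}-3-methyl-3-(4-methyl-3-oxopentyl)hex-5-enal F3. An amine-catalysed 5-(enolexo)-exo-trig aldolisation (pyrrolidine, AcOH) then closes the cyclopentane to hydroxy aldehyde 11.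

Step 9. What may go wrong: poor facial selectivity if the chelate does not form, and retro-aldol cleavage or C3a epimerisation of the β-hydroxy aldehyde. Fallback, from 9, returning at 12: the β-lactone 9 is opened with MeNH(OMe)·HCl and Me2AlCl to (1R,2S,5R)-2-[(1R)-1-{[tert-butyl(dimethyl)silyl]oxy}prop-2-en-1-yl]-5-hydroxy-N-methoxy-N,2-dimethyl-5-(propan-2-yl)cyclopentane-1-carboxamide F4. CH2=C(CH3)CH2MgCl converts it to 1-[(1R,2S,5R)-2-[(1R)-1-{[tert-butyl(dimethyl)silyl]oxy}prop-2-en-1-yl]-5-hydroxy-2-methyl-5-(propan-2-yl)cyclopentyl]-3-methylbut-3-en-1-one F5. Reagent-controlled Corey–Bakshi–Shibata reduction (BH3·SMe2, (R)-2-methyl-CBS-oxazaborolidine) then sets C4 and gives 12.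

Step 13. What may go wrong: slow acylation of the neopentylic C8 alcohol and Z-to-E isomerisation of the angeloyl group. Fallback, from 15, returning at 16: 15 is esterified with 2-[bis(2,2,2-trifluoroethoxy)phosphoryl]propanoic acid (DCC, DMAP) to (3R,3aS,4S,8R,8aS)-8-({2-[bis(2,2,2-trifluoroethoxy)phosphoryl]propanoyl}oxy)-3-hydroxy-6,8a-dimethyl-3-(propan-2-yl)-1,2,3,3a,4,5,8,8a-octahydroazulen-4-yl 3,4-dimethoxybenzoate F6. A Still–Gennari olefination with acetaldehyde (KN(SiMe3)2, 18-crown-6, THF, −78 °C) then builds the (Z)-2-methylbut-2-enoate in place and gives 16.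

**Further compounds**
F1 | step 6 | 2-(2-bromoethyl)-2-(propan-2-yl)-1,3-dioxolane | BrCCC1(C(C)C)OCCO1
F2 | step 6 | (3S,4R)-4-{[tert-butyl(dimethyl)silyl]oxy}-3-methyl-3-{2-[2-(propan-2-yl)-1,3-dioxolan-2-yl]ethyl}hex-5-enal | C=C[C@@H](O[Si](C)(C)C(C)(C)C)[C@@](C)(CCC1(C(C)C)OCCO1)CC=O
F3 | step 6 | (3S,4R)-4-{[tert-butyl(dimethyl)silyl]oxy}-3-methyl-3-(4-methyl-3-oxopentyl)hex-5-enal | C=C[C@@H](O[Si](C)(C)C(C)(C)C)[C@@](C)(CCC(=O)C(C)C)CC=O
F4 | step 9 | (1R,2S,5R)-2-[(1R)-1-{[tert-butyl(dimethyl)silyl]oxy}prop-2-en-1-yl]-5-hydroxy-N-methoxy-N,2-dimethyl-5-(propan-2-yl)cyclopentane-1-carboxamide | C=C[C@@H](O[Si](C)(C)C(C)(C)C)[C@@]1(C)CC[C@@](O)(C(C)C)[C@@H]1C(=O)N(C)OC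
F5 | step 9 | 1-[(1R,2S,5R)-2-[(1R)-1-{[tert-butyl(dimethyl)silyl]oxy}prop-2-en-1-yl]-5-hydroxy-2-methyl-5-(propan-2-yl)cyclopentyl]-3-methylbut-3-en-1-one | C=C[C@@H](O[Si](C)(C)C(C)(C)C)[C@@]1(C)CC[C@@](O)(C(C)C)[C@@H]1C(=O)CC(C)=C
F6 | step 13 | (3R,3aS,4S,8R,8aS)-8-({2-[bis(2,2,2-trifluoroethoxy)phosphoryl]propanoyl}oxy)-3-hydroxy-6,8a-dimethyl-3-(propan-2-yl)-1,2,3,3a,4,5,8,8a-octahydroazulen-4-yl 3,4-dimethoxybenzoate | CC(C(=O)O[C@@H]1C=C(C)C[C@H](OC(=O)c2ccc(OC)c(OC)c2)[C@@H]2[C@]1(C)CC[C@@]2(O)C(C)C)P(=O)(OCC(F)(F)F)OCC(F)(F)F
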